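## Retrosynthetic overview
1. Hypercalin B ⇒ an aromatic 3-(cyclopentylmethyl)-2,4,6-trihydroxybenzophenone plus two prenyl bromides. The last free ring carbon is alkylated twice with dearomatisation, as a prenyl transferase would do, and this is the final step.
2. That arene ⇒ 2,4,6-trihydroxybenzophenone (from phloroglucinol and benzoyl chloride) plus a formylcyclopentane. The aryl–CH2 bond is made through an o-quinone methide that is reduced as it forms.
3. Formylcyclopentane ⇒ open-chain 2,3-epoxygeranial by C-2/C-6 closure, ended by loss of H from C-8. Bond, oxygen atom and termination match the presumed closure of the 2',3'-epoxygeranyl chain. The closure is run as a radical, so the formyl group makes the epoxide open at C-2.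
4. Epoxygeranial ⇒ geraniol. Sharpless epoxidation fixes the carbinol centre, and the other two centres follow from it.
5. Ring order: the phenyl and six-membered rings are bought. The cyclopentane is the only ring made (step 3). It is closed before the union because an epoxide beside free ortho-phenols would collapse to a dihydrobenzofuran.

Assumption: the presumed biosynthesis is taken as C-geranylation of 2,4,6-trihydroxybenzophenone, 2',3'-epoxidation, C-2'–C-6' closure with loss of H-8', and gem-diprenylation; the target is drawn in the enol tautomer of the given SMILES.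

## Route

Step 1
Reactants: 1 geraniol [(2E)-3,7-dimethylocta-2,6-dien-1-ol]
Product: 2 (2S,3S)-2,3-epoxygeraniol {[(2S,3S)-3-methyl-3-(4-methylpent-3-en-1-yl)oxiran-2-yl]methanol}
Conditions: Ti(OiPr)4 (5 mol %), L-(+)-diethyl tartrate (6 mol %), t-BuOOH (1.5 equiv), 4 Å MS, CH2Cl2, −20 °C
Reagents that add atoms: tert-butyl hydroperoxide, CC(C)(C)OO
Why: Katsuki–Sharpless asymmetric epoxidation; the allylic OH binds titanium so only the 2,3-alkene reacts, and the L-(+)-tartrate delivers oxygen to the face that gives the (2S,3S)-epoxide (about 95 % ee), which sets the C-3–O centre that becomes the (S)-carbinol carbon of the target.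

Step 2
Reactants: 2 (2S,3S)-2,3-epoxygeraniol
Product: 3 (2R,3S)-2,3-epoxygeranial [(2R,3S)-3-methyl-3-(4-methylpent-3-en-1-yl)oxirane-2-carbaldehyde]
Conditions: TEMPO (10 mol %), PhI(OAc)2 (1.1 equiv), CH2Cl2, 0 °C to rt
Reagents that add atoms: none
Why: Oxoammonium (TEMPO) oxidation of a primary alcohol stops at the aldehyde and leaves the epoxide and the trisubstituted alkene alone; no stereocentre is touched, and the C-2 descriptor changes from S to R only because CHO outranks C-3.

Step 3
Reactants: 3 (2R,3S)-2,3-epoxygeranial
Product: 4 (1R,2S,5S)-2-methyl-5-(prop-1-en-2-yl)-2-[(trimethylsilyl)oxy]cyclopentane-1-carbaldehyde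
Conditions: Cp2TiCl2 (10 mol %), Mn dust, Me3SiCl (4 equiv), 2,4,6-collidine (7 equiv), THF (5 mM), slow addition of 3, rt
Reagents that add atoms: chlorotrimethylsilane, C[Si](C)(C)Cl
Why: Proposed new method: Cp2TiCl (trivalent titanium, kept dilute by the Mn/Me3SiCl/collidine turnover) opens the epoxide by single-electron transfer, and because the formyl group stabilises a radical at C-2 the C-2–O bond breaks (as in the known Cp2TiCl reduction of α,β-epoxy ketones to β-hydroxy ketones) rather than the C-3–O bond of an ordinary Nugent–RajanBabu opening, so oxygen stays on C-3 with its configuration; the electrophilic α-formyl radical then adds 5-exo to the electron-rich C-6=C-7 alkene through a Beckwith–Houk chair with the bulky OTiCp2Cl group pseudo-equatorial, which places the new ring C-5 substituent trans to oxygen; a second Cp2TiCl traps the tertiary radical, which loses a β-hydride from a methyl group to give the isopropenyl group, and the enolisable C-1 settles trans to both isopropenyl and methyl; closest known reaction types are the titanocene-catalysed radical epoxide–olefin (epoxypolyene) cyclisation and the α,β-epoxy ketone reduction.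

Step 4
Reactants: 5 phloroglucinol (benzene-1,3,5-triol); 6 benzoyl chloride
Product: 7 2,4,6-trihydroxybenzophenone [phenyl(2,4,6-trihydroxyphenyl)methanone]
Conditions: AlCl3 (3.5 equiv), PhNO2, 65 °C; then aq HCl
Reagents that add atoms: benzoyl chloride 6, O=C(Cl)c1ccccc1
Why: Friedel–Crafts acylation of a very electron-rich arene; the first acyl group, chelated to aluminium, deactivates the ring so the reaction stops at mono-benzoylation, and no stereocentre is formed.

Step 5
Reactants: 4 (1R,2S,5S)-2-methyl-5-(prop-1-en-2-yl)-2-[(trimethylsilyl)oxy]cyclopentane-1-carbaldehyde; 7 2,4,6-trihydroxybenzophenone (2 equiv)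
Product: 10 (3-{[(1R,2S,5S)-2-hydroxy-2-methyl-5-(prop-1-en-2-yl)cyclopentyl]methyl}-2,4,6-trihydroxyphenyl)(phenyl)methanone, via o-quinone methide 8 (not isolated), via silyl ether 9 (not isolated)
Conditions: L-proline (20 mol %), Hantzsch ester (diethyl 2,6-dimethyl-1,4-dihydropyridine-3,5-dicarboxylate, 1.3 equiv), EtOH–CH2Cl2, rt; then citric acid, MeOH–H2O, rt
Reagents that add atoms: none
Why: Three-component reductive alkylation (Knoevenagel-type condensation, then transfer hydrogenation); the free nucleophilic ring carbon of the acylphloroglucinol condenses with the aldehyde to give o-quinone methide 8, whose exocyclic carbon takes hydride from the Hantzsch ester faster than a second hindered arene can add; no new stereocentre arises, ring C-1 stays enolisable until the hydride transfer and so is fixed in its most stable arrangement (trans to isopropenyl and to methyl, cis to oxygen), and the silyl ether blocks retro-aldol cleavage until the citric acid work-up removes it.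

Step 6
Reactants: 10 (3-{[(1R,2S,5S)-2-hydroxy-2-methyl-5-(prop-1-en-2-yl)cyclopentyl]methyl}-2,4,6-trihydroxyphenyl)(phenyl)methanone; 11 prenyl bromide (1-bromo-3-methylbut-2-ene, 2.4 equiv)
Product: 13 hypercalin B [2-benzoyl-3,5-dihydroxy-4-{[(1R,2S,5S)-2-hydroxy-2-methyl-5-(prop-1-en-2-yl)cyclopentyl]methyl}-6,6-bis(3-methylbut-2-en-1-yl)cyclohexa-2,4-dien-1-one], via 5-prenyl arene 12 (not isolated)
Conditions: KOH (3.5 equiv), H2O–MeOH, 0 °C to rt; then 1 M HCl
Reagents that add atoms: prenyl bromide 11, CC(C)=CCBr (two equivalents are built in)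
Why: Alkylative dearomatisation of an acylphloroglucinol (lupulone-type C-prenylation); the first prenyl group enters the only free ring carbon, and the second enters the same carbon because the other alkylated carbon carries the much bulkier β-branched cyclopentylmethyl group; the new quaternary carbon bears two identical groups and is not stereogenic, and the tertiary alcohol and the three ring stereocentres are inert to aqueous base.

## Compound list
1 | geraniol, (2E)-3,7-dimethylocta-2,6-dien-1-ol | CC(C)=CCC/C(C)=C/CO | starting material
2 | (2S,3S)-2,3-epoxygeraniol | CC(C)=CCC[C@]1(C)O[C@H]1CO | intermediate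
3 | (2R,3S)-2,3-epoxygeranial | CC(C)=CCC[C@]1(C)O[C@H]1C=O | intermediate
4 | (1R,2S,5S)-2-methyl-5-(prop-1-en-2-yl)-2-[(trimethylsilyl)oxy]cyclopentane-1-carbaldehyde | C=C(C)[C@H]1CC[C@](C)(O[Si](C)(C)C)[C@@H]1C=O | intermediate
5 | phloroglucinol | Oc1cc(O)cc(O)c1 | starting material
6 | benzoyl chloride | O=C(Cl)c1ccccc1 | starting material
7 | 2,4,6-trihydroxybenzophenone | O=C(c1ccccc1)c1c(O)cc(O)cc1O | intermediate
8 | o-quinone methide from 4 and 7 (exocyclic alkene geometry not defined) | C=C(C)[C@H]1CC[C@](C)(O[Si](C)(C)C)[C@@H]1C=C1C(=O)C(C(=O)c2ccccc2)=C(O)C=C1O | intermediate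
9 | trimethylsilyl ether of 10 | C=C(C)[C@H]1CC[C@](C)(O[Si](C)(C)C)[C@@H]1Cc1c(O)cc(O)c(C(=O)c2ccccc2)c1O | intermediate
10 | (3-{[(1R,2S,5S)-2-hydroxy-2-methyl-5-(prop-1-en-2-yl)cyclopentyl]methyl}-2,4,6-trihydroxyphenyl)(phenyl)methanone | C=C(C)[C@H]1CC[C@](C)(O)[C@@H]1Cc1c(O)cc(O)c(C(=O)c2ccccc2)c1O | intermediate
11 | prenyl bromide | CC(C)=CCBr | starting material
12 | 5-prenyl derivative of 10 (fully substituted arene) | C=C(C)[C@H]1CC[C@](C)(O)[C@@H]1Cc1c(O)c(CC=C(C)C)c(O)c(C(=O)c2ccccc2)c1O | intermediate
13 | hypercalin B | C=C(C)[C@H]1CC[C@](C)(O)[C@@H]1CC1=C(O)C(CC=C(C)C)(CC=C(C)C)C(=O)C(C(=O)c2ccccc2)=C1O | target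

## Step count and risks
Total step count: 6. Longest linear sequence: 5 (steps 1, 2, 3, 5, 6).

**Step 3 (highest risk).** The α-formyl radical may be reduced to a titanium enolate before it cyclises, and the selectivity at ring C-5 rests on the size of the titanoxy group. The fallback sets out from 3 and comes back at 4. It moves the closure from the epoxide opening to an enamine radical cation.
- Compound 3 is deliberately over-reduced with excess Cp2TiCl (from Cp2TiCl2 and Zn) in THF–MeOH at −78 °C to (3S)-3-hydroxy-3,7-dimethyloct-6-enal F1.
- N-(trimethylsilyl)imidazole converts this to (3S)-3,7-dimethyl-3-[(trimethylsilyl)oxy]oct-6-enal F2.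
- F2 is cyclised by SOMO organocatalysis. The catalyst is 5-benzyl-2-tert-butyl-3-methylimidazolidin-4-one trifluoroacetate, in the enantiomer matched to the (1R) centre. The oxidant is [Fe(phen)3](SbF6)3 (a one-electron oxidant of trivalent iron) with Na2HPO4 in DME at −30 °C.
- The catalyst fixes C-1, the chair transition state places the isopropenyl group trans to the formyl group, and loss of a proton from the tertiary cation gives 4.

**Step 5.** The hindered β-silyloxy aldehyde may eliminate silanol under amine catalysis, or the o-quinone methide may be caught by a second arene. The fallback sets out from 7 and comes back at 13. It dearomatises 7 first.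
- Prenyl bromide 11 (2 equiv) and NaOMe in MeOH give, through 3-prenyl-2,4,6-trihydroxybenzophenone F3, the triketone 2-benzoyl-3,5-dihydroxy-6,6-bis(3-methylbut-2-enyl)cyclohexa-2,4-dien-1-one F4. F4 is separated from its 3,5-diprenyl isomer; the material is cheap, so a modest yield is bearable.
- F4 is a true cyclic 1,3-dione CH acid, the substrate class for which proline/Hantzsch-ester reductive alkylation is established.
- With 4 it gives the alkylidene triketone F5, which is reduced in situ to hypercalin B trimethylsilyl ether F6.
- Citric acid then frees 13, and step 6 is no longer needed.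

**Step 6.** O-prenylation, or quaternisation at the wrong ring carbon, may erode the yield. The fallback sets out from 10 and comes back at 13. It replaces the two SN2 alkylations with allylation by zerovalent palladium followed by olefin metathesis.
- Compound 10, allyl methyl carbonate and Pd(PPh3)4 in THF give, through the 5-allyl arene F7, the gem-diallyl dienone F8.
- O-allyl ethers re-ionise under these conditions and drain to carbon, and the ligated π-allyl electrophile keeps the preference for the less hindered carbon.
- Double cross-metathesis of F8 with 2-methylbut-2-ene (as solvent) and the second-generation Grubbs catalyst turns both allyl groups into prenyl groups. The 1,1-disubstituted isopropenyl group is too hindered to take part.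

## Further compounds
F1 | step 3 | (3S)-3-hydroxy-3,7-dimethyloct-6-enal | CC(C)=CCC[C@](C)(O)CC=O
F2 | step 3 | (3S)-3,7-dimethyl-3-[(trimethylsilyl)oxy]oct-6-enal | CC(C)=CCC[C@](C)(O[Si](C)(C)C)CC=O
F3 | step 5 | 3-prenyl-2,4,6-trihydroxybenzophenone | CC(C)=CCc1c(O)cc(O)c(C(=O)c2ccccc2)c1O
F4 | step 5 | 2-benzoyl-3,5-dihydroxy-6,6-bis(3-methylbut-2-enyl)cyclohexa-2,4-dien-1-one | OC1=CC(O)=C(C(=O)c2ccccc2)C(=O)C1(CC=C(C)C)CC=C(C)C
F5 | step 5 | alkylidene triketone from F4 and 4 (exocyclic alkene geometry not defined) | C=C(C)[C@H]1CC[C@](C)(O[Si](C)(C)C)[C@@H]1C=C1C(=O)C(CC=C(C)C)(CC=C(C)C)C(=O)C(C(=O)c2ccccc2)=C1O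
F6 | step 5 | hypercalin B trimethylsilyl ether | C=C(C)[C@H]1CC[C@](C)(O[Si](C)(C)C)[C@@H]1CC1=C(O)C(CC=C(C)C)(CC=C(C)C)C(=O)C(C(=O)c2ccccc2)=C1O
F7 | step 6 | 5-allyl arene (5-allyl derivative of 10) | C=C(C)[C@H]1CC[C@](C)(O)[C@@H]1Cc1c(O)c(CC=C)c(O)c(C(=O)c2ccccc2)c1O
F8 | step 6 | gem-diallyl dienone (6,6-diallyl analogue of hypercalin B) | C=C(C)[C@H]1CC[C@](C)(O)[C@@H]1CC1=C(O)C(CC=C)(CC=C)C(=O)C(C(=O)c2ccccc2)=C1O
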